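**Strategy**

Everything rests on the C13–C16 bond of ring D (ent-kaurane numbering). On ring C the C15 acyl arm of quaternary C8 lies 1,3 to C13 across C14, so a C16 keto-carbenoid on that arm is delivered onto a C12=C13 alkene: one operation forms C13–C16, closes ring D and fixes C13, at the price of a temporary trachylobane-type cyclopropane (C12–C13–C16). Reductive scission of C12–C16 and exo-face hydroxylation of the C16 enolate then give the bicyclo[3.2.1]octane ketol. The precursor is a cis-fused spirolactone–cyclohexene bearing a 2-diazopropanoyl group on C8, made by butadiene Diels–Alder addition to a 3-propanoyl-dihydropyranone built on an enantioenriched ring A enone.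

Key step: step 7

Numbering (remark): ent-kaurane locants are used for all compounds. Ring A = C1–C5 and C10 (C1 ketone, C2=C3, C4 gem-dimethyl, C5 bearing C6). The lactone is C10–C20–O–C7(=O)–C8–C9. Ring C = C8, C9, C11, C12, C13, C14. Ring D = C8, C14, C13, C16, C15 (C15 ketone, C16 bearing OH and the C17 methyl).

Assumption: 4,4-dimethylcyclohexa-2,5-dien-1-one (1) is taken as a catalogue compound. In step 1 the ligand antipode that delivers the (5S) adduct is the one used.

**Step 1**
Reactants: 1 4,4-dimethylcyclohexa-2,5-dien-1-one; 2 (chloromethyl)dimethylphenylsilane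
Product: 4 (5S)-5-[(dimethylphenylsilyl)methyl]-4,4-dimethylcyclohex-2-en-1-one, via Grignard reagent 3 (not isolated)
Conditions: 2, Mg, THF, 40 °C; then 1, CuBr·SMe2 (5 mol %), enantiopure 1-[2-(diphenylphosphino)ferrocenyl]ethyldicyclohexylphosphine (6 mol %), t-BuOMe, −75 °C; aqueous work-up
Reagents that add atoms: magnesium, [Mg] (its atom is carried only in 3)
Why: Copper-catalysed asymmetric conjugate addition of a Grignard reagent desymmetrises the dienone, the chiral diphosphine–copper complex choosing one of the two enantiotopic faces of an enone unit, which sets C5 and leaves the C2=C3 enone untouched because the magnesium enolate is inert to a second addition.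

**Step 2**
Reactants: 4 (5S)-5-[(dimethylphenylsilyl)methyl]-4,4-dimethylcyclohex-2-en-1-one
Product: 6 (5S,6R)-5-[(dimethylphenylsilyl)methyl]-4,4-dimethyl-6-[(triethylsilyloxy)methyl]cyclohex-2-en-1-one, via lithium aldolate 5 (not isolated)
Conditions: LiN(SiMe3)2, THF, −78 °C; CH2O (monomer in THF), −78 °C; Et3SiCl, −78 → 0 °C
Reagents that add atoms: formaldehyde, C=O; chlorotriethylsilane, CC[Si](Cl)(CC)CC; lithium bis(trimethylsilyl)amide, [Li+].C[Si](C)(C)[N-][Si](C)(C)C (lithium is carried only in 5)
Why: Deprotonation can occur only at C10 (C4 is quaternary, C2 vinylic), and aldol addition to formaldehyde with in situ O-silylation should give the trans C20 silyloxymethyl ketone, whose C10 configuration is erased in step 4.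

**Step 3**
Reactants: 7 ethyl 3-oxopentanoate
Product: 8 ethyl 2-(ethoxymethylidene)-3-oxopentanoate (E/Z mixture)
Conditions: HC(OEt)3, Ac2O, 130 °C
Reagents that add atoms: triethyl orthoformate, CCOC(OCC)OCC
Why: Orthoformate condensation of an active methylene compound, driven by acetic anhydride trapping the ethanol, gives the alkoxymethylene β-keto ester; no stereocentre is formed.

**Step 4**
Reactants: 6 (5S,6R)-5-[(dimethylphenylsilyl)methyl]-4,4-dimethyl-6-[(triethylsilyloxy)methyl]cyclohex-2-en-1-one; 8 ethyl 2-(ethoxymethylidene)-3-oxopentanoate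
Product: 10 (6S,11R)-11-[(dimethylphenylsilyl)methyl]-10,10-dimethyl-4-propanoyl-2-oxaspiro[5.5]undeca-4,8-diene-3,7-dione, via β-ethoxy Michael adduct 9 (not isolated)
Conditions: LiN(i-Pr)2, THF, −78 °C; 8, −78 °C; AcOH; then 1 M HCl/THF, rt; then p-TsOH·H2O (cat.), PhMe, 80 °C
Reagents that add atoms: none
Why: The C10 lithium enolate should add to the ethoxymethylene acceptor (Michael addition, then acid-mediated loss of ethanol) on the face anti to the pseudoaxial C5 silylmethyl group, which sets quaternary C10 with C9 trans to C6, and the acid also removes the triethylsilyl group so that the C20 hydroxyl lactonises onto the ester, both alkene isomers converging on the lactone.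

**Step 5**
Reactants: 10 spirolactone dienophile; 11 buta-1,3-diene
Product: 12 (5R,8S,9S,10S) Diels–Alder adduct, the cis-fused spirolactone–cyclohexene with propanoyl on C8, C12=C13 alkene and C6 silane
Conditions: buta-1,3-diene (excess), ZnCl2, CH2Cl2, 0 °C → rt, sealed tube
Reagents that add atoms: none
Why: The zinc-chelated 3-acyl-5,6-dihydropyran-2-one is a doubly activated dienophile, and butadiene should add suprafacially (Diels–Alder) to the C8=C9 face syn to the flat C1 carbonyl and anti to C5 and its substituents, which sets C8 and C9 (cis fusion, C15 cis to H9) relative to C10, while the singly activated ring A enone with its quaternary γ-carbon should not compete.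

**Step 6**
Reactants: 12 Diels–Alder adduct
Product: 14 (5R,8S,9S,10S) 2-diazopropanoyl ketone (C16 diazo), via trifluoroacetyl diketone 13 (not isolated)
Conditions: LiN(SiMe3)2, THF, −78 °C; CF3CO2CH2CF3, −78 °C; then MeSO2N3, Et3N, H2O, MeCN, rt
Reagents that add atoms: methanesulfonyl azide, CS(=O)(=O)N=[N+]=[N-]; 2,2,2-trifluoroethyl trifluoroacetate, O=C(OCC(F)(F)F)C(F)(F)F (its atoms are carried only in 13)
Why: C16 is the only enolisable position, and detrifluoroacetylative diazo transfer (Regitz-type) should convert the ethyl ketone into the 2-diazopropanoyl group without touching the non-enolisable enone and lactone.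

**Step 7**
Reactants: 14 2-diazopropanoyl ketone
Product: 15 cyclopropyl ketone with the C12–C13–C16 cyclopropane cis-fused to ring C on the face syn to C15, C17 methyl on C16, C6 silane
Conditions: Rh2(O2CCMe3)4 (1 mol %), CH2Cl2, −20 °C → rt, slow addition of 14
Reagents that add atoms: none
Why: The rhodium carboxylate decomposes the diazo ketone to an electrophilic keto-carbenoid at C16, which adds in a concerted, asynchronous [2+1] manner to the C12=C13 alkene (intramolecular cyclopropanation of a γ,δ-unsaturated α-diazo ketone, the classical entry to bicyclo[3.1.0]hexan-2-ones). Ring D (C8–C15–C16–C13–C14) is closed by the C16–C13 bond, exo with respect to the alkene, and the cyclopropane (C12–C13–C16) by the C16–C12 bond in the same event. The new stereocentres C13, C12 and C16 are dictated by the substrate: the diazoacyl arm is axial on C8 and can reach only the alkene face syn to C15, so the cyclopropane is necessarily cis-fused and C13 acquires the target configuration. The step needs chemoselectivity over 1,2-hydride shift from the C17 methyl (vinyl ketone), over carbonyl-ylide formation with the C7 lactone carbonyl and over the ring A enone; the electron-rich cis-alkene held two atoms from C8, the remote electron-poor enone, the bulky electron-rich pivalate ligands, low temperature and slow addition should secure it. The cyclopropane is a temporary ring that step 9 opens at C12–C16.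

**Step 8**
Reactants: 15 cyclopropyl ketone (C6 silane)
Product: 16 cyclopropyl ketone with free C6 hydroxyl
Conditions: Hg(OAc)2, AcOOH, AcOH, rt
Reagents that add atoms: peracetic acid, CC(=O)OO
Why: Fleming–Tamao oxidation (mercuridesilylation of the phenyl group, then peracid-induced 1,2-shift from silicon to oxygen with retention) should unmask the C6 hydroxymethyl at the one stage where the molecule has no enolisable ketone and no nucleophilic alkene.

**Step 9**
Reactants: 16 cyclopropyl ketone alcohol
Product: 17 (5R,8S,9S,10S,13R) bicyclo[3.2.1]octanone with C16 bearing H and methyl (C16 epimers)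
Conditions: SmI2 (2.2 equiv), t-BuOH (2 equiv), THF, −78 °C
Reagents that add atoms: none
Why: Single-electron transfer to the chelating β-keto lactone carbonyl gives a ketyl, and the cyclopropane bond best aligned with the carbonyl π system cleaves (the external C12–C16 bond, not the C13–C16 bond lying in the cyclopentanone plane); reduction and protonation of the C12 radical then give the bicyclo[3.2.1]octanone (reductive cyclopropyl ketone opening), the C16 configuration being inconsequential.

**Step 10**
Reactants: 17 bicyclo[3.2.1]octanone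
Product: 18 target CNP0530135.1
Conditions: KN(SiMe3)2 (2.5 equiv), THF, −78 °C; 3-phenyl-2-(phenylsulfonyl)oxaziridine, −78 °C; AcOH
Reagents that add atoms: 3-phenyl-2-(phenylsulfonyl)oxaziridine, O=S(=O)(c1ccccc1)N1OC1c1ccccc1
Why: The potassium enolate across C15–C16 (the only enolisable position) should be oxidised by the N-sulfonyloxaziridine on its exo face, syn to the one-carbon bridge C14 and away from the C11–C12 bridge, so that the hydroxyl is exo and the methyl endo (16S) as in the target, the primary alcohol being carried as its alkoxide.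

**Compound list**

1 | 4,4-dimethylcyclohexa-2,5-dien-1-one | CC1(C)C=CC(=O)C=C1 | starting material
2 | (chloromethyl)dimethylphenylsilane | C[Si](C)(CCl)c1ccccc1 | starting material
3 | [(dimethylphenylsilyl)methyl]magnesium chloride (formed in the flask) | C[Si](C)(C[Mg]Cl)c1ccccc1 | intermediate
4 | (5S)-5-[(dimethylphenylsilyl)methyl]-4,4-dimethylcyclohex-2-en-1-one | CC1(C)C=CC(=O)C[C@@H]1C[Si](C)(C)c1ccccc1 | intermediate
5 | lithium alkoxide of (5S,6R)-5-[(dimethylphenylsilyl)methyl]-6-(hydroxymethyl)-4,4-dimethylcyclohex-2-en-1-one (formed in the flask) | CC1(C)C=CC(=O)[C@@H](CO[Li])[C@@H]1C[Si](C)(C)c1ccccc1 | intermediate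
6 | (5S,6R)-5-[(dimethylphenylsilyl)methyl]-4,4-dimethyl-6-[(triethylsilyloxy)methyl]cyclohex-2-en-1-one | CC1(C)C=CC(=O)[C@@H](CO[Si](CC)(CC)CC)[C@@H]1C[Si](C)(C)c1ccccc1 | intermediate
7 | ethyl 3-oxopentanoate | CCC(=O)CC(=O)OCC | starting material
8 | ethyl 2-(ethoxymethylidene)-3-oxopentanoate (E/Z mixture) | CCOC=C(C(=O)CC)C(=O)OCC | intermediate
9 | β-ethoxy keto ester Michael adduct of 6 and 8 (formed in the flask): C10 quaternary with C9 trans to C6, mixture at C8 and C9 | CC1(C)C=CC(=O)[C@@](CO[Si](CC)(CC)CC)(C(OCC)C(C(=O)CC)C(=O)OCC)[C@@H]1C[Si](C)(C)c1ccccc1 | intermediate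
10 | (6S,11R)-11-[(dimethylphenylsilyl)methyl]-10,10-dimethyl-4-propanoyl-2-oxaspiro[5.5]undeca-4,8-diene-3,7-dione | CC1(C)C=CC(=O)[C@]2(COC(=O)C(C(=O)CC)=C2)[C@@H]1C[Si](C)(C)c1ccccc1 | intermediate
11 | buta-1,3-diene | C=CC=C | starting material
12 | (5R,8S,9S,10S) Diels–Alder adduct: cis-fused spirolactone–cyclohexene, propanoyl on C8, C12=C13 alkene, C6 dimethylphenylsilyl | CC1(C)C=CC(=O)[C@]2(COC(=O)[C@@]3(C(=O)CC)CC=CC[C@H]32)[C@@H]1C[Si](C)(C)c1ccccc1 | intermediate
13 | C16-trifluoroacetyl derivative of 12 (formed in the flask; mixture at C16) | CC1(C)C=CC(=O)[C@]2(COC(=O)[C@@]3(C(=O)C(C)C(=O)C(F)(F)F)CC=CC[C@H]32)[C@@H]1C[Si](C)(C)c1ccccc1 | intermediate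
14 | (5R,8S,9S,10S) 2-diazopropanoyl ketone (diazo group on C16) | CC1(C)C=CC(=O)[C@]2(COC(=O)[C@@]3(C(=O)C(C)=[N+]=[N-])CC=CC[C@H]32)[C@@H]1C[Si](C)(C)c1ccccc1 | intermediate
15 | cyclopropyl ketone: C12–C13–C16 cyclopropane cis-fused to ring C syn to C15, C17 methyl on C16, C6 dimethylphenylsilyl | CC1(C)C=CC(=O)[C@]2(COC(=O)[C@@]34C[C@H]5[C@@H](C[C@H]32)[C@@]5(C)C4=O)[C@@H]1C[Si](C)(C)c1ccccc1 | intermediate
16 | cyclopropyl ketone with free C6 hydroxyl | CC1(C)C=CC(=O)[C@]2(COC(=O)[C@@]34C[C@H]5[C@@H](C[C@H]32)[C@@]5(C)C4=O)[C@@H]1CO | intermediate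
17 | (5R,8S,9S,10S,13R) 16-deoxy ketone: bicyclo[3.2.1]octan-15-one with H and methyl on C16 (C16 epimers) | CC1(C)C=CC(=O)[C@]2(COC(=O)[C@@]34C[C@@H](CC[C@H]32)C(C)C4=O)[C@@H]1CO | intermediate
18 | CNP0530135.1, (5R,8S,9S,10S,13R,16S): 6,16-dihydroxy-1,15-dioxo-6,7-secokaur-2-ene 7,20-lactone | CC1(C)C=CC(=O)[C@]2(COC(=O)[C@@]34C[C@@H](CC[C@H]32)[C@](C)(O)C4=O)[C@@H]1CO | target

**Step count and risks**

Total steps: 10. Longest linear sequence: 9 (steps 1, 2 and 4 to 10; step 3 is a one-step side branch).

The three steps most likely to fail: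

Step 4. The hindered, fully substituted C10 enolate may fail to add to 8, the adduct may revert on warming, or the enolate may lose triethylsilanolate by β-elimination. Fallback, from 6 back to 10: the C9 carbon would be introduced alone. Trimethylsilyl triflate and Et3N should convert 6 into the trimethylsilyl dienol ether F1. Trimethyl orthoformate with catalytic trimethylsilyl triflate (Mukaiyama-type acetal alkylation, again anti to the C5 substituent) should then give the C10-quaternary β-keto dimethyl acetal F2. Knoevenagel condensation of F2 with 7 under TiCl4/pyridine would give the alkylidene keto ester F3, and the acid treatment of step 4 (desilylation, lactonisation) would return the route to 10.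

Step 7. The carbenoid may be diverted into 1,2-hydride shift (vinyl ketone) or into carbonyl-ylide formation with the lactone carbonyl before it reaches the alkene. Fallback, from 12 back to 17: the same C13–C16 bond would be closed by a radical. LiN(SiMe3)2 followed by N-bromosuccinimide should give the C16 bromo ketone F4. Bu3SnH with azobisisobutyronitrile under high dilution should cyclise the C16 radical onto C13 and reduce the resulting C12 radical, giving the C6-silyl bicyclo[3.2.1]octanone F5. Fleming–Tamao oxidation as in step 8 would rejoin the route at 17.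

Step 9. Electron transfer may also reach the ring A enone, or the C15 ketone may be over-reduced once the enolate is protonated. Fallback, from 16 back to 17: the cyclopropane would be opened by a two-electron path. Iodotrimethylsilane (from Me3SiCl and NaI, MeCN, 0 °C) should attack C12 with inversion in a homoconjugate addition that cleaves the same C12–C16 bond, giving after aqueous work-up the 12-iodo ketone F6. Dehalogenation with Bu3SnH and azobisisobutyronitrile would return the route to 17.

**Further compounds**

F1 | step 4 | trimethylsilyl dienol ether of 6 (C1–O–SiMe3, C1=C10) | CC1(C)C=CC(O[Si](C)(C)C)=C(CO[Si](CC)(CC)CC)[C@@H]1C[Si](C)(C)c1ccccc1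
F2 | step 4 | C10-quaternary β-keto dimethyl acetal (C9 as CH(OMe)2, trans to C6; C20 triethylsilyl ether) | CC1(C)C=CC(=O)[C@@](CO[Si](CC)(CC)CC)(C(OC)OC)[C@@H]1C[Si](C)(C)c1ccccc1
F3 | step 4 | alkylidene keto ester: ethyl 2-alkylidene-3-oxopentanoate with C9=C8, C20 triethylsilyl ether (E/Z mixture) | CC1(C)C=CC(=O)[C@@](CO[Si](CC)(CC)CC)(C=C(C(=O)CC)C(=O)OCC)[C@@H]1C[Si](C)(C)c1ccccc1
F4 | step 7 | C16 bromo ketone: 2-bromopropanoyl analogue of 12 (mixture at C16) | CC1(C)C=CC(=O)[C@]2(COC(=O)[C@@]3(C(=O)C(C)Br)CC=CC[C@H]32)[C@@H]1C[Si](C)(C)c1ccccc1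
F5 | step 7 | C6-dimethylphenylsilyl analogue of 17 (C16 epimers) | CC1(C)C=CC(=O)[C@]2(COC(=O)[C@@]34C[C@@H](CC[C@H]32)C(C)C4=O)[C@@H]1C[Si](C)(C)c1ccccc1
F6 | step 9 | 12-iodo derivative of 17, iodide anti to the C15–C16 bridge (C16 epimers) | CC1(C)C=CC(=O)[C@]2(COC(=O)[C@@]34C[C@@H]([C@@H](I)C[C@H]32)C(C)C4=O)[C@@H]1CO
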